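The plan rests on forming the aryl ether bond O1–C8a of the pyran ring (ring B) last. O1 is the hydroxyl oxygen of the quaternary stereocentre C2, so it can be installed early, in the S configuration, by asymmetric epoxidation, and the cis C3=C4 alkene then holds it beside C8a of the benzene ring (ring A). A single palladium-catalysed intramolecular O-arylation of an aryl bromide therefore closes ring B and completes the skeleton without any bond to C2 being broken. Its substrate is a Z-styrenyl tertiary alcohol with bromine on C8a, a silyl-protected oxygen on C6 and the full cyclohexenyl-terminated chain on C2.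

Key step: step 13

Remark: chromene numbering is used (O1, C2, C3, C4, C4a, C5 to C8, C8a; ring A benzene, ring B pyran, ring C cyclohexene); the target is taken as the 2S, chain-E isomer that its SMILES encodes, and diethyl L-(+)-tartrate is chosen by analogy with the epoxidation of geraniol to its (2S,3S) epoxide.

Step 1
Reactants: 1 dihydro-β-ionone; 2 triethyl phosphonoacetate
Product: 3 ethyl (2E)-3-methyl-5-(2,6,6-trimethylcyclohex-1-en-1-yl)pent-2-enoate
Conditions: NaH, THF, 0 °C then 50 °C
Reagents that add atoms: none
Why: Horner–Wadsworth–Emmons olefination of the methyl ketone by the stabilised phosphonate carbanion should give mainly the E trisubstituted enoate, because the oxaphosphetane leading to it places the ester away from the larger ketone substituent, and the hindered ring alkene is inert.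

Step 2
Reactants: 3 ethyl (2E)-3-methyl-5-(2,6,6-trimethylcyclohex-1-en-1-yl)pent-2-enoate
Product: 4 (2E)-3-methyl-5-(2,6,6-trimethylcyclohex-1-en-1-yl)pent-2-en-1-ol
Conditions: iBu2AlH (2.2 equiv), CH2Cl2, −78 °C to 0 °C; aq potassium sodium tartrate; chromatography to remove the minor 2Z alcohol
Reagents that add atoms: none
Why: Ester reduction with diisobutylaluminium hydride proceeds by 1,2-hydride delivery and should give the allylic alcohol with the alkene geometry intact.

Step 3
Reactants: 4 (2E)-3-methyl-5-(2,6,6-trimethylcyclohex-1-en-1-yl)pent-2-en-1-ol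
Product: 5 2-[(3E)-5-bromo-3-methylpent-3-en-1-yl]-1,3,3-trimethylcyclohex-1-ene
Conditions: CBr4, PPh3, CH2Cl2, 0 °C; triturated with pentane, used crude
Reagents that add atoms: tetrabromomethane, BrC(Br)(Br)Br
Why: Appel bromination converts the primary allylic alcohol through its alkoxyphosphonium salt by SN2 attack of bromide under neutral conditions, so neither alkene should migrate or isomerise.

Step 4
Reactants: 5 2-[(3E)-5-bromo-3-methylpent-3-en-1-yl]-1,3,3-trimethylcyclohex-1-ene; 6 ethyl acetoacetate
Product: 9 (5E)-6-methyl-8-(2,6,6-trimethylcyclohex-1-en-1-yl)oct-5-en-2-one, via keto ester 7 (not isolated), via keto acid 8 (not isolated)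
Conditions: 6 (2 equiv), NaH, THF, 0 °C to rt; then NaOH, EtOH/H2O, 60 °C; then 2 M HCl to pH 3, 50 °C
Reagents that add atoms: none
Why: Acetoacetic ester ketone synthesis: the sodium enolate of 6 is C-alkylated by the primary allylic bromide in an SN2 reaction, and saponification followed by decarboxylation of the β-keto acid should leave the methyl ketone with the E alkene unchanged.

Step 5
Reactants: 9 (5E)-6-methyl-8-(2,6,6-trimethylcyclohex-1-en-1-yl)oct-5-en-2-one; 2 triethyl phosphonoacetate
Product: 10 ethyl (2E,6E)-3,7-dimethyl-9-(2,6,6-trimethylcyclohex-1-en-1-yl)nona-2,6-dienoate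
Conditions: NaH, THF, 0 °C then 50 °C
Reagents that add atoms: none
Why: Horner–Wadsworth–Emmons olefination as in step 1 should extend the ketone to the enoate with the new C2=C3 alkene mainly E, the existing E alkene being a spectator.

Step 6
Reactants: 10 ethyl (2E,6E)-3,7-dimethyl-9-(2,6,6-trimethylcyclohex-1-en-1-yl)nona-2,6-dienoate
Product: 11 (2E,6E)-3,7-dimethyl-9-(2,6,6-trimethylcyclohex-1-en-1-yl)nona-2,6-dien-1-ol
Conditions: iBu2AlH (2.2 equiv), CH2Cl2, −78 °C to 0 °C; aq potassium sodium tartrate; chromatography to remove the minor 2Z alcohol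
Reagents that add atoms: none
Why: Ester reduction with diisobutylaluminium hydride, as in step 2, should deliver the E,E allylic alcohol needed for directed epoxidation.

Step 7
Reactants: 11 (2E,6E)-3,7-dimethyl-9-(2,6,6-trimethylcyclohex-1-en-1-yl)nona-2,6-dien-1-ol
Product: 12 [(2S,3S)-3-methyl-3-[(3E)-4-methyl-6-(2,6,6-trimethylcyclohex-1-en-1-yl)hex-3-en-1-yl]oxiran-2-yl]methanol
Conditions: Ti(OiPr)4 (10 mol%), diethyl L-(+)-tartrate (12 mol%), tBuOOH, 4 Å molecular sieves, CH2Cl2, −20 °C
Reagents that add atoms: tert-butyl hydroperoxide, CC(C)(C)OO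
Why: Sharpless asymmetric epoxidation: the complex formed from Ti(OiPr)4 and the tartrate binds the allylic hydroxyl, so only the C2=C3 alkene is oxidised, and with the L-(+)-tartrate oxygen should be delivered to the face that gives the (2S,3S) epoxide, as it does for geraniol, which fixes the quaternary carbon that becomes C2 of the chromene.

Step 8
Reactants: 12 [(2S,3S)-3-methyl-3-[(3E)-4-methyl-6-(2,6,6-trimethylcyclohex-1-en-1-yl)hex-3-en-1-yl]oxiran-2-yl]methanol
Product: 13 (2S,3R)-3-(chloromethyl)-2-methyl-2-[(3E)-4-methyl-6-(2,6,6-trimethylcyclohex-1-en-1-yl)hex-3-en-1-yl]oxirane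
Conditions: PPh3, CCl4, NaHCO3, reflux
Reagents that add atoms: tetrachloromethane, ClC(Cl)(Cl)Cl
Why: Appel chlorination replaces the primary hydroxyl by chloride through SN2 attack on the alkoxyphosphonium salt without opening the epoxide, so both stereocentres are kept (the descriptor of the CH carbon changes only because chlorine alters the priorities).

Step 9
Reactants: 13 (2S,3R)-3-(chloromethyl)-2-methyl-2-[(3E)-4-methyl-6-(2,6,6-trimethylcyclohex-1-en-1-yl)hex-3-en-1-yl]oxirane
Product: 14 (3S,6E)-3,7-dimethyl-9-(2,6,6-trimethylcyclohex-1-en-1-yl)non-6-en-1-yn-3-ol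
Conditions: n-BuLi (3.2 equiv), THF, −40 °C to −20 °C; then H2O, 0 °C
Reagents that add atoms: none
Why: Base-induced fragmentation of a 2,3-epoxy chloride to a propargylic alcohol: lithiation of the chloromethyl carbon triggers β-elimination that opens the epoxide, a second dehydrochlorination forms the alkyne, and because the bond between oxygen and the quaternary carbon is never broken the tertiary carbinol should keep the S configuration.

Step 10
Reactants: 15 4-bromo-3-iodophenol
Product: 16 (4-bromo-3-iodophenoxy)tri(propan-2-yl)silane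
Conditions: iPr3SiCl, imidazole, DMF, rt
Reagents that add atoms: chlorotri(propan-2-yl)silane, CC(C)[Si](Cl)(C(C)C)C(C)C
Why: Silylation of the phenol with the hindered chlorosilane under imidazole catalysis should give a silyl ether that survives amine, hydrogenation and carbonate conditions.

Step 11
Reactants: 14 (3S,6E)-3,7-dimethyl-9-(2,6,6-trimethylcyclohex-1-en-1-yl)non-6-en-1-yn-3-ol; 16 (4-bromo-3-iodophenoxy)tri(propan-2-yl)silane
Product: 17 (3S,6E)-1-[2-bromo-5-(triisopropylsilyloxy)phenyl]-3,7-dimethyl-9-(2,6,6-trimethylcyclohex-1-en-1-yl)non-6-en-1-yn-3-ol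
Conditions: PdCl2(PPh3)2 (2 mol%), CuI (4 mol%), Et3N, THF, rt, degassed
Reagents that add atoms: none
Why: Sonogashira coupling: zerovalent palladium inserts much faster into the C–I bond than into the neighbouring C–Br bond at room temperature, so the copper acetylide of 14 should replace iodine only and leave the bromide for the ring closure.

Step 12
Reactants: 17 (3S,6E)-1-[2-bromo-5-(triisopropylsilyloxy)phenyl]-3,7-dimethyl-9-(2,6,6-trimethylcyclohex-1-en-1-yl)non-6-en-1-yn-3-ol
Product: 18 (1Z,3S,6E)-1-[2-bromo-5-(triisopropylsilyloxy)phenyl]-3,7-dimethyl-9-(2,6,6-trimethylcyclohex-1-en-1-yl)nona-1,6-dien-3-ol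
Conditions: H2 (1 atm), Pd/CaCO3 poisoned with Pb(OAc)2, quinoline, EtOAc, rt, stopped after one equivalent of H2
Reagents that add atoms: none
Why: Lindlar semihydrogenation adds H2 syn on the poisoned palladium surface and should stop at the Z alkene, while the tri- and tetrasubstituted chain alkenes and the aryl bromide are not reduced on this deactivated catalyst.

Step 13
Reactants: 18 (1Z,3S,6E)-1-[2-bromo-5-(triisopropylsilyloxy)phenyl]-3,7-dimethyl-9-(2,6,6-trimethylcyclohex-1-en-1-yl)nona-1,6-dien-3-ol
Product: 19 triisopropyl{[(2S)-2-methyl-2-[(3E)-4-methyl-6-(2,6,6-trimethylcyclohex-1-en-1-yl)hex-3-en-1-yl]-2H-chromen-6-yl]oxy}silane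
Conditions: Pd(OAc)2 (3 mol%), 2-(di-tert-butylphosphino)-1,1'-binaphthyl (4 mol%), Cs2CO3 (1.5 equiv), toluene, 70 °C, degassed
Reagents that add atoms: none
Why: Pd(OAc)2 is reduced in the flask to a zerovalent palladium species carrying one phosphine, which inserts into the C8a–Br bond; Cs2CO3 then removes the C2 hydroxyl proton and the alkoxide displaces bromide on divalent palladium to give a seven-membered oxapalladacycle (Pd, C8a, C4a, C4, C3, C2, O1), from which C–O reductive elimination releases the product and zerovalent palladium. The closest known reaction type is the Buchwald–Hartwig-type intramolecular etherification of aryl bromides with tertiary alcohols to six-membered cyclic aryl ethers, applied here to a tether that contains a Z alkene. Ring B closes in a six-membered exo mode at the ipso carbon C8a (formally 6-exo-trig), the bond being made by reductive elimination and not by direct nucleophilic attack. No stereocentre is created: C2, set in step 7, loses only its hydroxyl proton, so its S configuration should be carried through unchanged. The step needs chemoselectivity for C–O bond formation over Heck-type insertion, β-hydride elimination and protodebromination; the tertiary alkoxide has no hydrogen on the carbinol carbon, the chain alkenes are tri- and tetrasubstituted and remote, the Z geometry of C3=C4 holds O1 within reach of C8a, and the bulky electron-rich di-tert-butylphosphine speeds reductive elimination. The triisopropylsilyl ether keeps the C6 oxygen from becoming a competing phenoxide nucleophile under the carbonate base.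

Step 14
Reactants: 19 triisopropyl{[(2S)-2-methyl-2-[(3E)-4-methyl-6-(2,6,6-trimethylcyclohex-1-en-1-yl)hex-3-en-1-yl]-2H-chromen-6-yl]oxy}silane
Product: 20 (2S)-2-methyl-2-[(3E)-4-methyl-6-(2,6,6-trimethylcyclohex-1-en-1-yl)hex-3-en-1-yl]-2H-chromen-6-ol
Conditions: Bu4NF, AcOH (1:1), THF, 0 °C
Reagents that add atoms: none
Why: Fluoride-mediated desilylation is driven by Si–F bond formation, and the acetic acid buffer protonates the phenoxide as it forms, so the electron-rich chromenol should be released without base-induced oxidation and without affecting C2 or the alkenes.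

Compound list
1 | dihydro-β-ionone, 4-(2,6,6-trimethylcyclohex-1-en-1-yl)butan-2-one | CC(=O)CCC1=C(C)CCCC1(C)C | starting material
2 | triethyl phosphonoacetate | CCOC(=O)CP(=O)(OCC)OCC | starting material
3 | ethyl (2E)-3-methyl-5-(2,6,6-trimethylcyclohex-1-en-1-yl)pent-2-enoate | CCOC(=O)/C=C(\C)CCC1=C(C)CCCC1(C)C | intermediate
4 | (2E)-3-methyl-5-(2,6,6-trimethylcyclohex-1-en-1-yl)pent-2-en-1-ol | OC/C=C(\C)CCC1=C(C)CCCC1(C)C | intermediate
5 | 2-[(3E)-5-bromo-3-methylpent-3-en-1-yl]-1,3,3-trimethylcyclohex-1-ene | BrC/C=C(\C)CCC1=C(C)CCCC1(C)C | intermediate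
6 | ethyl acetoacetate | CCOC(=O)CC(C)=O | starting material
7 | ethyl (4E)-2-acetyl-5-methyl-7-(2,6,6-trimethylcyclohex-1-en-1-yl)hept-4-enoate, racemic at C2 (keto ester) | CCOC(=O)C(C/C=C(\C)CCC1=C(C)CCCC1(C)C)C(C)=O | intermediate
8 | (4E)-2-acetyl-5-methyl-7-(2,6,6-trimethylcyclohex-1-en-1-yl)hept-4-enoic acid, racemic at C2 (keto acid) | OC(=O)C(C/C=C(\C)CCC1=C(C)CCCC1(C)C)C(C)=O | intermediate
9 | (5E)-6-methyl-8-(2,6,6-trimethylcyclohex-1-en-1-yl)oct-5-en-2-one | CC(=O)CC/C=C(\C)CCC1=C(C)CCCC1(C)C | intermediate
10 | ethyl (2E,6E)-3,7-dimethyl-9-(2,6,6-trimethylcyclohex-1-en-1-yl)nona-2,6-dienoate | CCOC(=O)/C=C(\C)CC/C=C(\C)CCC1=C(C)CCCC1(C)C | intermediate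
11 | (2E,6E)-3,7-dimethyl-9-(2,6,6-trimethylcyclohex-1-en-1-yl)nona-2,6-dien-1-ol | OC/C=C(\C)CC/C=C(\C)CCC1=C(C)CCCC1(C)C | intermediate
12 | [(2S,3S)-3-methyl-3-[(3E)-4-methyl-6-(2,6,6-trimethylcyclohex-1-en-1-yl)hex-3-en-1-yl]oxiran-2-yl]methanol | OC[C@@H]1O[C@@]1(C)CC/C=C(\C)CCC2=C(C)CCCC2(C)C | intermediate
13 | (2S,3R)-3-(chloromethyl)-2-methyl-2-[(3E)-4-methyl-6-(2,6,6-trimethylcyclohex-1-en-1-yl)hex-3-en-1-yl]oxirane | ClC[C@@H]1O[C@@]1(C)CC/C=C(\C)CCC2=C(C)CCCC2(C)C | intermediate
14 | (3S,6E)-3,7-dimethyl-9-(2,6,6-trimethylcyclohex-1-en-1-yl)non-6-en-1-yn-3-ol | C#C[C@@](C)(O)CC/C=C(\C)CCC1=C(C)CCCC1(C)C | intermediate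
15 | 4-bromo-3-iodophenol | Oc1ccc(Br)c(I)c1 | starting material
16 | (4-bromo-3-iodophenoxy)tri(propan-2-yl)silane | CC(C)[Si](Oc1ccc(Br)c(I)c1)(C(C)C)C(C)C | intermediate
17 | (3S,6E)-1-[2-bromo-5-(triisopropylsilyloxy)phenyl]-3,7-dimethyl-9-(2,6,6-trimethylcyclohex-1-en-1-yl)non-6-en-1-yn-3-ol | Brc1ccc(O[Si](C(C)C)(C(C)C)C(C)C)cc1C#C[C@@](C)(O)CC/C=C(\C)CCC2=C(C)CCCC2(C)C | intermediate
18 | (1Z,3S,6E)-1-[2-bromo-5-(triisopropylsilyloxy)phenyl]-3,7-dimethyl-9-(2,6,6-trimethylcyclohex-1-en-1-yl)nona-1,6-dien-3-ol | Brc1ccc(O[Si](C(C)C)(C(C)C)C(C)C)cc1/C=C\[C@@](C)(O)CC/C=C(\C)CCC2=C(C)CCCC2(C)C | intermediate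
19 | triisopropyl{[(2S)-2-methyl-2-[(3E)-4-methyl-6-(2,6,6-trimethylcyclohex-1-en-1-yl)hex-3-en-1-yl]-2H-chromen-6-yl]oxy}silane | CC1=C(CC/C(C)=C/CC[C@@]2(C)C=Cc3cc(O[Si](C(C)C)(C(C)C)C(C)C)ccc3O2)C(C)(C)CCC1 | intermediate
20 | (2S)-2-methyl-2-[(3E)-4-methyl-6-(2,6,6-trimethylcyclohex-1-en-1-yl)hex-3-en-1-yl]-2H-chromen-6-ol | CC1=C(CC/C(C)=C/CC[C@@]2(C)C=Cc3cc(O)ccc3O2)C(C)(C)CCC1 | target

Total step count: 14. Longest linear sequence: 13 steps (steps 1 to 9 and 11 to 14, from 1 to 20); step 10 prepares the aryl partner.

Steps most likely to fail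

Step 13. After oxidative addition the hindered tertiary alkoxide may bind slowly and C–O reductive elimination may stall, so that protodebromination or β-carbon cleavage of the palladium alkoxide overtakes ring closure. The fallback sets out again from 18 and closes the same O1–C8a bond by a copper-mediated Ullmann-type O-arylation instead of palladium catalysis (CuI, 3,4,7,8-tetramethyl-1,10-phenanthroline, Cs2CO3, toluene, 110 °C). This runs through a copper alkoxide and a different bond-forming manifold, and it returns to the route at 19. It makes no compound outside the list (F0).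

Step 12. The heterogeneous hydrogenation may over-reduce the new styrenyl alkene, cleave the aryl C–Br bond by hydrogenolysis, or stall on the hindered alkyne. The fallback sets out from 17 and replaces hydrogenation by an electron-transfer reduction with zinc dust activated by Cu(OAc)2 and AgNO3 in MeOH/H2O/THF at rt (Boland reduction). This reduces aryl-conjugated propargylic alkynes to Z alkenes by stepwise electron transfer and protonation, uses no H2, and should leave isolated alkenes and the aryl bromide alone; it returns at 18. It makes no compound outside the list (F0).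

Step 5. Geometric control may be poor in the olefination of a methyl ketone whose two substituents differ little in size, leaving an E/Z mixture at C2=C3 that is hard to separate on valuable material. The fallback sets out from bromide 5 and builds the alkene by syn-carbometalation. Bromide 5 alkylates 3-lithio-1-(trimethylsilyl)propyne (from 1-(trimethylsilyl)propyne and n-BuLi, THF, −78 °C) to give the silyl enyne F1. K2CO3 in MeOH removes silicon to give the terminal enyne F2. Me3Al with catalytic Cp2ZrCl2 in ClCH2CH2Cl (zirconium-catalysed carboalumination) then adds methyl and aluminium syn across the alkyne, and the alkenylalane, after treatment with n-BuLi, is trapped with paraformaldehyde. This should give 11 directly, with the 2E geometry fixed by the syn addition. The sequence replaces steps 4 to 6 and returns at 11.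

Further compounds
F0 | step 13 | none | none
F0 | step 12 | none | none
F1 | step 5 | trimethyl[(5E)-6-methyl-8-(2,6,6-trimethylcyclohex-1-en-1-yl)oct-5-en-1-yn-1-yl]silane | C[Si](C)(C)C#CCC/C=C(\C)CCC1=C(C)CCCC1(C)C
F2 | step 5 | 2-[(3E)-3-methyloct-3-en-7-yn-1-yl]-1,3,3-trimethylcyclohex-1-ene | C#CCC/C=C(\C)CCC1=C(C)CCCC1(C)C
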